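All constants are invented; what happens was integrated by code.

Millimolar is the working unit of this flask: the solution holds 8.3 mM of target at saturation, and you charge 0.40 M of substrate.

substrate 0.40 M; time 1.5 min

- amount of target and crystals together at 1.5 min, in percent of the substrate charged
- the change that raises the amount of target and crystals together at 1.5 min, in percent of the substrate charged most ("none" if none brings more than 2 percentage points) (Monday's / Thursday's / none)
- amount of target and crystals together at 1.5 min, in percent of the substrate charged, after Monday's

- Monday's: doubling the dissolution coefficient of step 1, all else as stated
- Thursday's: doubling the solubility in step 1, all else as stated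

- for target the crystals are counted in
- as a solid, counted per litre of solution: crystals
- run time (flask): 1.5 min

    crystals ⇌ target, rate k1*(cs1 - [target]) while solid is left; crystals form when [target] > cs1 (cs1 = 8.3 mM, k1 = 0.077 s⁻¹)
    substrate ⇌ isomer of the product (K2 = 2.9, k2 = 0.0068 s⁻¹)
    substrate ⇌ target (K3 = 0.095, k3 = 0.051 s⁻¹)
    target → over-reaction product (k4 = 0.012 s⁻¹)

In the first instants substrate makes target at 20.4 mM s⁻¹, faster than the 2.72 mM s⁻¹ it gives to the isomer of the product. With the way back and over-reaction counted, I reckon that c(target) reaches saturation after about 0.460 s. Crystals start to form. The relaxation half-life of the substrate–target step, both ways together, is 1.18 s, far shorter than the run, so I treat dissolved target as a quasi-steady-state intermediate. It leaves at 0.626 s⁻¹ times its concentration, mainly by the way back, which is faster than crystallisation or over-reaction. Balancing gain against loss gives 33.6 mM for the fresh charge. This is the standing level: the c(target) at which making and using up balance for the substrate then present. Crystals grow at 0.077 s⁻¹ times its excess over saturation.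

In the middle, substrate sinks by two ways of about equal speed: to the isomer of the product at 0.0068 s⁻¹, and through target at 0.00725 s⁻¹, the part of that step not returned. Together they give, by my reckoning, 113 mM of substrate at the end. This figure leaves out two returns to substrate, the one from the isomer of the product and a term of 0.548 mM s⁻¹ from target, which comes from crystals growing on the excess over saturation and not on the whole of c(target), so it runs low.

With that substrate the standing level at the end comes to 10.2 mM, still above saturation. A straight-line mean of the level gives an excess of 13.6 mM. Multiplying by coefficient and time and adding the dissolved target, I commit to 26.2%. Monday's change moves the level to 30.8 mM at the start and 7.14 mM at the end, and the same reckoning gives 38.8%. Thursday's gives levels of 34.6 mM and 11.2 mM against a doubled saturation, a smaller excess. My choice is Monday's.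

The forecast gives 24.5%, picks Monday's and expects 33.5% after it, holding that “Crystallisation is the bottleneck”.

The flask gives 24.1%, and 34.4% after Monday's, a gain of 10 percentage points, while Thursday's moves it by −9.6 points. At 0.150 min dissolved target read 347% of saturation, which is 28.8 mM. The standing level for the substrate of that moment, 83.8% of the charge, is 28.3 mM.

Read the same flask at 40 s: the standing level there is 19.6 mM, and the same mean excess gives 19.0%. That flask gives 17.8%.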